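Ring A is a hexasubstituted acylphloroglucinol whose alternate carbons a1, a3 and a5 carry three different carbon groups (hydroxyalkenyl chain, bridge CH2 to ring B, isobutyryl) between oxygens at a2, a4 and a6. The route exploits that pattern by cutting ring A at a3–a4 and a5–a6. A [4+2] cycloaddition–aromatisation of an acyclic 2,4-disubstituted 1-methoxy-1,3-bis(trimethylsilyloxy)diene with an alkoxy ynone forms both bonds and the ring in one operation, each substituent arriving on a predetermined carbon. The diene precursor already carries ring B, joined through the future bridge carbon at C4, and the silyl-protected (R) side chain at C2. After the key step only protecting groups are removed.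

Key step: step 15

Remarks on the chemistry (they hold for the whole route):
- Labels: ring A a1–a6 as above; ring B b1 (bridge carbon), b2 and b4 (OH), b3 (acetyl), b5 (methyl), b6 (OMe); diene C1 (ketene acetal carbon) to C4.
- The alkyl ether that the cycloaddition leaves at a4 lies beside a ketone already chelated by the a6 hydroxyl. Chelation-directed dealkylation (MgI2 type) cannot be relied on there, and a primary alkyl group could not be told apart from the b6 methyl ether. The ynone therefore carries an isopropyl group, which BCl3 cleaves by ionisation. Ring B is protected with the same group, so one reagent frees all three phenols.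
- The base that makes the diene also enolises the ring B acetyl group. The precursor is therefore drawn and used with that ketone as its trimethylsilyl enol ether, which reverts on desilylation.
- Oxidising a prenyl group after ring A exists would have to be done beside five free phenols. The (R) carbinol is instead set before the key step and carried as a silyl ether on the same C5 carbon skeleton at C2 of the diene.
- C2 of the β-keto ester is formed as a mixture of epimers; this is of no consequence because it becomes sp2 in the next step.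

Step 1
Reactants: 1 2,4,6-trihydroxytoluene
Product: 2 1-(2,4,6-trihydroxy-3-methylphenyl)ethan-1-one
Conditions: AcCl, AlCl3, PhNO2/CH2Cl2, 0 → 50 °C; aq. HCl
Reagents that add atoms: acetyl chloride, CC(Cl)=O
Why: Friedel–Crafts acylation of the electron-rich ring, in which the two open positions of 1 are equivalent and the first acyl group deactivates the ring towards a second.

Step 2
Reactants: 2 1-(2,4,6-trihydroxy-3-methylphenyl)ethan-1-one
Product: 3 1-(2,6-dihydroxy-4-methoxy-3-methylphenyl)ethan-1-one
Conditions: Me2SO4 (1.0 equiv), K2CO3 (1.0 equiv), acetone, 20 → 56 °C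
Reagents that add atoms: dimethyl sulfate, COS(=O)(=O)OC
Why: Williamson etherification, selective because the hydroxyl para to the acetyl group is the most acidic and the only one not hydrogen-bonded to the carbonyl.

Step 3
Reactants: 3 1-(2,6-dihydroxy-4-methoxy-3-methylphenyl)ethan-1-one
Product: 4 3-acetyl-2,4-dihydroxy-6-methoxy-5-methylbenzaldehyde
Conditions: Cl2CHOMe, TiCl4, CH2Cl2, 0 → 20 °C; then 1 M aq. HCl
Reagents that add atoms: dichloromethyl methyl ether, COC(Cl)Cl; water, O
Why: Rieche formylation at the single unsubstituted ring carbon, which lies ortho and para to oxygen and is directed by the titanium phenoxides.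

Step 4
Reactants: 4 3-acetyl-2,4-dihydroxy-6-methoxy-5-methylbenzaldehyde
Product: 5 3-acetyl-6-methoxy-5-methyl-2,4-di(propan-2-yloxy)benzaldehyde
Conditions: 2-iodopropane, Cs2CO3, DMF, 50 °C
Reagents that add atoms: 2-iodopropane, CC(C)I
Why: Williamson etherification of both chelated phenols as cesium phenoxides; the isopropyl ethers tolerate strong base and silylation and are later removed by ionising cleavage.

Step 5
Reactants: 5 3-acetyl-6-methoxy-5-methyl-2,4-di(propan-2-yloxy)benzaldehyde; 6 diethyl [2-[methoxy(methyl)amino]-2-oxoethyl]phosphonate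
Product: 7 (2E)-3-[3-acetyl-6-methoxy-5-methyl-2,4-di(propan-2-yloxy)phenyl]-N-methoxy-N-methylprop-2-enamide
Conditions: LiCl, DBU, MeCN, 20 °C
Reagents that add atoms: none
Why: Horner–Wadsworth–Emmons olefination under mild amine/LiCl conditions, which should give the (E)-enamide without enolising the aryl methyl ketone.

Step 6
Reactants: 7 (2E)-3-[3-acetyl-6-methoxy-5-methyl-2,4-di(propan-2-yloxy)phenyl]-N-methoxy-N-methylprop-2-enamide
Product: 8 3-[3-acetyl-6-methoxy-5-methyl-2,4-di(propan-2-yloxy)phenyl]-N-methoxy-N-methylpropanamide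
Conditions: H2 (1 atm), Pd/C, EtOAc, 20 °C
Reagents that add atoms: none
Why: Heterogeneous catalytic hydrogenation of the conjugated C=C bond; the hindered di-ortho-substituted aryl ketone and the amide N–O bond should survive at atmospheric pressure.

Step 7
Reactants: 9 methyl 4-chloro-4-oxobutanoate; 10 isopropenylmagnesium bromide
Product: 12 methyl 5-methyl-4-oxohex-5-enoate, via isopropenylzinc chloride 11 (not isolated)
Conditions: ZnCl2, THF, 0 °C; then 9, Pd(PPh3)4 (3 mol %), 0 → 20 °C
Reagents that add atoms: none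
Why: Negishi acylation, in which the alkenylzinc couples with the acid chloride under palladium catalysis and leaves the methyl ester untouched.

Step 8
Reactants: 12 methyl 5-methyl-4-oxohex-5-enoate
Product: 13 methyl (4R)-4-hydroxy-5-methylhex-5-enoate
Conditions: (S)-2-methyl-CBS-oxazaborolidine [(3aS)-1-methyl-3,3-diphenyltetrahydro-1H,3H-pyrrolo[1,2-c][1,3,2]oxazaborole] (15 mol %), catecholborane, toluene, −78 °C; MeOH, pH 7 buffer
Reagents that add atoms: none
Why: Corey–Bakshi–Shibata reduction, in which the isopropenyl group acts as the large substituent so that the (S)-oxazaborolidine directs hydride to the face giving the (R) carbinol, while catecholborane at low temperature avoids hydroboration of the alkene.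

Step 9
Reactants: 13 methyl (4R)-4-hydroxy-5-methylhex-5-enoate
Product: 14 methyl (4R)-4-[tert-butyl(dimethyl)silyl]oxy-5-methylhex-5-enoate
Conditions: TBSOTf, 2,6-lutidine, CH2Cl2, −78 → 0 °C
Reagents that add atoms: tert-butyldimethylsilyl trifluoromethanesulfonate, CC(C)(C)[Si](C)(C)OS(=O)(=O)C(F)(F)F
Why: Silylation of the secondary alcohol with the silyl triflate at low temperature, fast enough to outrun lactonisation of the γ-hydroxy ester and without effect on the stereocentre.

Step 10
Reactants: 8 3-[3-acetyl-6-methoxy-5-methyl-2,4-di(propan-2-yloxy)phenyl]-N-methoxy-N-methylpropanamide; 14 methyl (4R)-4-[tert-butyl(dimethyl)silyl]oxy-5-methylhex-5-enoate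
Product: 17 methyl 5-[3-acetyl-6-methoxy-5-methyl-2,4-di(propan-2-yloxy)phenyl]-2-[(2R)-2-[tert-butyl(dimethyl)silyl]oxy-3-methylbut-3-en-1-yl]-3-oxopentanoate (C2 epimers), via aryl ketone lithium enolate 15 (not isolated), via ester lithium enolate 16 (not isolated)
Conditions: 8, LiN(SiMe3)2 (1.05 equiv), THF, −78 °C; 14, LiN(iPr)2 (1.4 equiv), THF, −78 °C; combine, −78 → −20 °C; aq. NH4Cl
Reagents that add atoms: none
Why: Claisen-type acylation of an ester enolate by a Weinreb amide, whose chelated tetrahedral adduct prevents over-addition; converting the aryl methyl ketone into its lithium enolate beforehand shields it from proton transfer and attack, the new C2 centre is formed without control, and the (R) carbinol, which is not alpha to a carbonyl, is untouched.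

Step 11
Reactants: 17 methyl 5-[3-acetyl-6-methoxy-5-methyl-2,4-di(propan-2-yloxy)phenyl]-2-[(2R)-2-[tert-butyl(dimethyl)silyl]oxy-3-methylbut-3-en-1-yl]-3-oxopentanoate
Product: 18 methyl 5-[3-acetyl-6-methoxy-5-methyl-2,4-di(propan-2-yloxy)phenyl]-2-[(2R)-2-[tert-butyl(dimethyl)silyl]oxy-3-methylbut-3-en-1-yl]-3-(trimethylsilyloxy)pent-2-enoate (E/Z mixture)
Conditions: Me3SiCl, Et3N, toluene, 20 °C; filtration under argon
Reagents that add atoms: chlorotrimethylsilane, C[Si](C)(C)Cl
Why: O-silylation of the β-keto ester enol under soft enolisation with an amine base, which leaves the far less acidic aryl methyl ketone alone.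

Step 12
Reactants: 18 methyl 5-[3-acetyl-6-methoxy-5-methyl-2,4-di(propan-2-yloxy)phenyl]-2-[(2R)-2-[tert-butyl(dimethyl)silyl]oxy-3-methylbut-3-en-1-yl]-3-(trimethylsilyloxy)pent-2-enoate
Product: 20 (3Z)-1-methoxy-1,3-bis(trimethylsilyloxy)buta-1,3-diene bearing the (2R)-2-[tert-butyl(dimethyl)silyl]oxy-3-methylbut-3-en-1-yl group at C2 and the [6-methoxy-5-methyl-2,4-di(propan-2-yloxy)-3-[1-(trimethylsilyloxy)ethenyl]phenyl]methyl group at C4, via dilithium dienolate 19 (not isolated)
Conditions: LiN(iPr)2 (2.3 equiv), THF, −78 °C; Me3SiCl, −78 → 20 °C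
Reagents that add atoms: chlorotrimethylsilane, C[Si](C)(C)Cl
Why: Deprotonation at the γ-carbon of the β-silyloxy enoate and O-silylation of the dienolate is the standard entry to 1-alkoxy-1,3-bis(silyloxy)dienes; the second equivalent of base converts the ring B acetyl group into its silyl enol ether, which masks it during the cycloaddition.

Step 13
Reactants: 21 trichloroethylene; 22 propan-2-ol
Product: 24 (E)-1,2-dichloro-1-(propan-2-yloxy)ethene, via potassium propan-2-olate 23 (not isolated)
Conditions: KH, THF, 0 → 20 °C; then 21, −50 → 20 °C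
Reagents that add atoms: none
Why: Net vinylic substitution of chloride by the alkoxide through elimination–addition, a general route to 1,2-dichlorovinyl ethers as ynol ether precursors.

Step 14
Reactants: 24 (E)-1,2-dichloro-1-(propan-2-yloxy)ethene; 25 N-methoxy-N,2-dimethylpropanamide
Product: 27 4-methyl-1-(propan-2-yloxy)pent-1-yn-3-one, via lithium isopropoxyethynide 26 (not isolated)
Conditions: n-BuLi (2.3 equiv), THF, −78 → −40 °C; then 25, −78 → 0 °C; cold aq. NH4Cl
Reagents that add atoms: none
Why: Dehydrochlorination and chlorine–lithium exchange give the lithium alkoxyacetylide, which adds once to the Weinreb amide because the chelated adduct persists until work-up (Weinreb ketone synthesis).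

Step 15
Reactants: 20 (3Z)-1-methoxy-1,3-bis(trimethylsilyloxy)buta-1,3-diene bearing the (2R)-2-[tert-butyl(dimethyl)silyl]oxy-3-methylbut-3-en-1-yl group at C2 and the ring B arylmethyl group at C4; 27 4-methyl-1-(propan-2-yloxy)pent-1-yn-3-one
Product: 30 1-[3-[[3-acetyl-6-methoxy-5-methyl-2,4-di(propan-2-yloxy)phenyl]methyl]-5-[(2R)-2-[tert-butyl(dimethyl)silyl]oxy-3-methylbut-3-en-1-yl]-4,6-dihydroxy-2-(propan-2-yloxy)phenyl]-2-methylpropan-1-one, via cyclohexadiene cycloadduct 28 (not isolated), via ring A bis(trimethylsilyl) ether 29 (not isolated)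
Conditions: toluene (1 M), 25 → 60 °C; then NH4F, MeOH, 0 → 20 °C
Reagents that add atoms: none
Why: Proposed new method: the diene terminus C4 (largest HOMO coefficient, future a3) should bond to the isopropoxy-bearing β-carbon of the ynone (largest LUMO coefficient, polarised by the ketone) and the α-carbon of the developing allenolate (future a5) to the ketene acetal carbon C1 (future a6), after which 1,4-loss of methanol from 28 and fluoride desilylation of 29 give the arene. The closest known reaction type is the Diels–Alder/aromatisation of 1-alkoxy-1,3-bis(silyloxy)buta-1,3-dienes with acetylenic ketones and esters to give resorcinols; untested here are a dienophile with a donor oxygen on its β-carbon and a diene substituted at both C2 and C4. Ring A, the only ring formed, closes in the [4+2] mode, either concerted and asynchronous or, in the stepwise limit, by Mukaiyama–Michael addition followed by 6-exo-trig attack on the silylated ester carbon. No stereocentre is created, since C4 of 28 becomes planar on aromatisation, and the (R) silyloxy carbon lies outside the reacting π system and cannot epimerise. The step needs one orientation, secured by matching the polarisation of the two partners, which puts the isopropoxy group between the bridge carbon and the isobutyryl carbon; closure through C1 and not C2 is secured by the C2 substituent, because an aldol-type closure through C2 cannot aromatise and is reversible. The ring B silyl enol ether is far less nucleophilic than the ketene acetal diene and should not compete.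

Step 16
Reactants: 30 1-[3-[[3-acetyl-6-methoxy-5-methyl-2,4-di(propan-2-yloxy)phenyl]methyl]-5-[(2R)-2-[tert-butyl(dimethyl)silyl]oxy-3-methylbut-3-en-1-yl]-4,6-dihydroxy-2-(propan-2-yloxy)phenyl]-2-methylpropan-1-one
Product: 31 1-[3-[(3-acetyl-2,4-dihydroxy-6-methoxy-5-methylphenyl)methyl]-5-[(2R)-2-[tert-butyl(dimethyl)silyl]oxy-3-methylbut-3-en-1-yl]-2,4,6-trihydroxyphenyl]-2-methylpropan-1-one
Conditions: BCl3 (1 M in CH2Cl2), CH2Cl2, −78 → −10 °C; MeOH, then aq. NaHCO3
Reagents that add atoms: none
Why: Lewis-acid ether cleavage in which BCl3 removes the three isopropyl groups by ionising C–O scission, a path closed to the b6 methyl ether at this temperature and independent of chelation to the already engaged isobutyryl carbonyl, while the hindered secondary silyl ether is a poor donor towards boron.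

Step 17
Reactants: 31 1-[3-[(3-acetyl-2,4-dihydroxy-6-methoxy-5-methylphenyl)methyl]-5-[(2R)-2-[tert-butyl(dimethyl)silyl]oxy-3-methylbut-3-en-1-yl]-2,4,6-trihydroxyphenyl]-2-methylpropan-1-one
Product: 32 1-[3-[(3-acetyl-2,4-dihydroxy-6-methoxy-5-methylphenyl)methyl]-2,4,6-trihydroxy-5-[(2R)-2-hydroxy-3-methylbut-3-en-1-yl]phenyl]-2-methylpropan-1-one (CNP0162925.1)
Conditions: HF·pyridine, pyridine, THF, 0 → 20 °C
Reagents that add atoms: none
Why: Fluoride-mediated desilylation under buffered, weakly acidic conditions breaks only the Si–O bond, so the (R) configuration set in step 8 is kept, and it avoids both phenoxide formation and acid-induced cyclisation of an ortho phenol onto the isopropenyl group.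

Compound list
1 | 2,4,6-trihydroxytoluene | Cc1c(O)cc(O)cc1O | starting material
2 | 1-(2,4,6-trihydroxy-3-methylphenyl)ethan-1-one | CC(=O)c1c(O)cc(O)c(C)c1O | intermediate
3 | 1-(2,6-dihydroxy-4-methoxy-3-methylphenyl)ethan-1-one | CC(=O)c1c(O)cc(OC)c(C)c1O | intermediate
4 | 3-acetyl-2,4-dihydroxy-6-methoxy-5-methylbenzaldehyde | CC(=O)c1c(O)c(C=O)c(OC)c(C)c1O | intermediate
5 | 3-acetyl-6-methoxy-5-methyl-2,4-di(propan-2-yloxy)benzaldehyde | CC(=O)c1c(OC(C)C)c(C=O)c(OC)c(C)c1OC(C)C | intermediate
6 | diethyl [2-[methoxy(methyl)amino]-2-oxoethyl]phosphonate | CCOP(=O)(CC(=O)N(C)OC)OCC | starting material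
7 | (2E)-3-[3-acetyl-6-methoxy-5-methyl-2,4-di(propan-2-yloxy)phenyl]-N-methoxy-N-methylprop-2-enamide | CC(=O)c1c(OC(C)C)c(/C=C/C(=O)N(C)OC)c(OC)c(C)c1OC(C)C | intermediate
8 | 3-[3-acetyl-6-methoxy-5-methyl-2,4-di(propan-2-yloxy)phenyl]-N-methoxy-N-methylpropanamide | CC(=O)c1c(OC(C)C)c(CCC(=O)N(C)OC)c(OC)c(C)c1OC(C)C | intermediate
9 | methyl 4-chloro-4-oxobutanoate | COC(=O)CCC(Cl)=O | starting material
10 | isopropenylmagnesium bromide | C=C(C)[Mg]Br | starting material
11 | isopropenylzinc chloride | C=C(C)[Zn]Cl | intermediate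
12 | methyl 5-methyl-4-oxohex-5-enoate | C=C(C)C(=O)CCC(=O)OC | intermediate
13 | methyl (4R)-4-hydroxy-5-methylhex-5-enoate | C=C(C)[C@H](O)CCC(=O)OC | intermediate
14 | methyl (4R)-4-[tert-butyl(dimethyl)silyl]oxy-5-methylhex-5-enoate | C=C(C)[C@H](O[Si](C)(C)C(C)(C)C)CCC(=O)OC | intermediate
15 | lithium enolate of 8 at the ring B acetyl group | [Li]OC(=C)c1c(OC(C)C)c(CCC(=O)N(C)OC)c(OC)c(C)c1OC(C)C | intermediate
16 | lithium enolate of ester 14 | C=C(C)[C@H](O[Si](C)(C)C(C)(C)C)CC=C(O[Li])OC | intermediate
17 | methyl 5-[3-acetyl-6-methoxy-5-methyl-2,4-di(propan-2-yloxy)phenyl]-2-[(2R)-2-[tert-butyl(dimethyl)silyl]oxy-3-methylbut-3-en-1-yl]-3-oxopentanoate (C2 epimers) | COC(=O)C(C[C@@H](O[Si](C)(C)C(C)(C)C)C(C)=C)C(=O)CCc1c(OC(C)C)c(C(C)=O)c(OC(C)C)c(C)c1OC | intermediate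
18 | methyl 5-[3-acetyl-6-methoxy-5-methyl-2,4-di(propan-2-yloxy)phenyl]-2-[(2R)-2-[tert-butyl(dimethyl)silyl]oxy-3-methylbut-3-en-1-yl]-3-(trimethylsilyloxy)pent-2-enoate (E/Z mixture) | COC(=O)C(C[C@@H](O[Si](C)(C)C(C)(C)C)C(C)=C)=C(O[Si](C)(C)C)CCc1c(OC(C)C)c(C(C)=O)c(OC(C)C)c(C)c1OC | intermediate
19 | dilithium species from 18: ester dienolate and ring B acetyl enolate | COC(O[Li])=C(C[C@@H](O[Si](C)(C)C(C)(C)C)C(C)=C)C(O[Si](C)(C)C)=CCc1c(OC(C)C)c(C(=C)O[Li])c(OC(C)C)c(C)c1OC | intermediate
20 | (3Z)-1-methoxy-1,3-bis(trimethylsilyloxy)buta-1,3-diene with the (2R)-2-[tert-butyl(dimethyl)silyl]oxy-3-methylbut-3-en-1-yl group at C2 and the [6-methoxy-5-methyl-2,4-di(propan-2-yloxy)-3-[1-(trimethylsilyloxy)ethenyl]phenyl]methyl group at C4 (key-step precursor) | COC(O[Si](C)(C)C)=C(C[C@@H](O[Si](C)(C)C(C)(C)C)C(C)=C)/C(O[Si](C)(C)C)=C/Cc1c(OC(C)C)c(C(=C)O[Si](C)(C)C)c(OC(C)C)c(C)c1OC | intermediate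
21 | trichloroethylene | ClC=C(Cl)Cl | starting material
22 | propan-2-ol | CC(C)O | starting material
23 | potassium propan-2-olate | CC(C)[O-].[K+] | intermediate
24 | (E)-1,2-dichloro-1-(propan-2-yloxy)ethene | CC(C)O/C(Cl)=C\Cl | intermediate
25 | N-methoxy-N,2-dimethylpropanamide | CC(C)C(=O)N(C)OC | starting material
26 | lithium 2-(propan-2-yloxy)ethynide | [Li]C#COC(C)C | intermediate
27 | 4-methyl-1-(propan-2-yloxy)pent-1-yn-3-one | CC(C)OC#CC(=O)C(C)C | intermediate
28 | cyclohexa-1,4-diene cycloadduct: C1 (OMe, OSiMe3), C2 (side chain), C3 (OSiMe3), C4 (H, CH2–ring B), C5 (O-isopropyl), C6 (isobutyryl); C4 epimers | COC1(O[Si](C)(C)C)C(C[C@@H](O[Si](C)(C)C(C)(C)C)C(C)=C)=C(O[Si](C)(C)C)C(Cc2c(OC(C)C)c(C(=C)O[Si](C)(C)C)c(OC(C)C)c(C)c2OC)C(OC(C)C)=C1C(=O)C(C)C | intermediate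
29 | a2,a6-bis(trimethylsilyl) ether of 30 with the ring B acetyl group as trimethylsilyl enol ether | C=C(C)[C@H](O[Si](C)(C)C(C)(C)C)Cc1c(O[Si](C)(C)C)c(Cc2c(OC(C)C)c(C(=C)O[Si](C)(C)C)c(OC(C)C)c(C)c2OC)c(OC(C)C)c(C(=O)C(C)C)c1O[Si](C)(C)C | intermediate
30 | 1-[3-[[3-acetyl-6-methoxy-5-methyl-2,4-di(propan-2-yloxy)phenyl]methyl]-5-[(2R)-2-[tert-butyl(dimethyl)silyl]oxy-3-methylbut-3-en-1-yl]-4,6-dihydroxy-2-(propan-2-yloxy)phenyl]-2-methylpropan-1-one (key-step product) | C=C(C)[C@H](O[Si](C)(C)C(C)(C)C)Cc1c(O)c(Cc2c(OC(C)C)c(C(C)=O)c(OC(C)C)c(C)c2OC)c(OC(C)C)c(C(=O)C(C)C)c1O | intermediate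
31 | 1-[3-[(3-acetyl-2,4-dihydroxy-6-methoxy-5-methylphenyl)methyl]-5-[(2R)-2-[tert-butyl(dimethyl)silyl]oxy-3-methylbut-3-en-1-yl]-2,4,6-trihydroxyphenyl]-2-methylpropan-1-one | C=C(C)[C@H](O[Si](C)(C)C(C)(C)C)Cc1c(O)c(Cc2c(O)c(C(C)=O)c(O)c(C)c2OC)c(O)c(C(=O)C(C)C)c1O | intermediate
32 | 1-[3-[(3-acetyl-2,4-dihydroxy-6-methoxy-5-methylphenyl)methyl]-2,4,6-trihydroxy-5-[(2R)-2-hydroxy-3-methylbut-3-en-1-yl]phenyl]-2-methylpropan-1-one | C=C(C)[C@H](O)Cc1c(O)c(Cc2c(O)c(C(C)=O)c(O)c(C)c2OC)c(O)c(C(=O)C(C)C)c1O | target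

Total step count: 17. Longest linear sequence: 12 steps (steps 1–6, 10–12, 15–17).

Steps most likely to fail

Step 15. The first C–C bond may not form because the isopropoxy donor lowers the electrophilicity of the ynone, or the sequence may stop after that bond if silyl transfer to the allenolate outruns ring closure. The fallback, built from known reaction types, sets out from 17 and returns at 31; it closes ring A by base-mediated Claisen cyclisation of a triketo ester. Methyl 4-methyl-3-oxopentanoate is ketalised with ethane-1,2-diol (TsOH, toluene, water removal) to methyl 2-[2-(propan-2-yl)-1,3-dioxolan-2-yl]acetate F1. The trianion of 17 (LiN(iPr)2, 3.3 equiv, THF, −78 → 0 °C; C2, acetyl and C4 deprotonated) is acylated at C4 by F1 to give the ketal-protected 4-substituted 3,5-dioxo ester F2. Pyridinium p-toluenesulfonate in wet acetone removes the ketal to give the 3,5,7-trioxo ester F3. Mg(OMe)2 in MeOH then closes C6 onto the ester carbon with loss of methanol, giving the ring A triol with ring B still as its bis(isopropyl) ether F4; the a4 hydroxyl is free from the outset. BCl3 under the conditions of step 16 removes the two ring B isopropyl groups and gives 31.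

Step 16. Boron may ionise the allylic silyl ether, HCl may add to the isopropenyl group, or slow cleavage at a4 may force temperatures at which the b6 methyl ether is lost. The fallback sets out from 30 and returns at 32; it exchanges the silyl ether for electron-poor acetates before the Lewis acid is used. HF·pyridine frees the carbinol to give the side-chain alcohol F5. Ac2O, Et3N and 4-(dimethylamino)pyridine acetylate the carbinol and the a2 and a6 phenols to give the triacetate F6. This deactivates the allylic C–O bond towards ionisation and frees the isobutyryl carbonyl to chelate boron together with the a4 isopropoxy group, so that BCl3 at −78 °C should suffice and give the de-isopropylated triacetate F7. K2CO3 in MeOH at 0 °C removes the three acetates to give 32.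

Step 10. Proton transfer from the amide α-position or from residual aryl methyl ketone to the ester enolate, or slow addition to the hindered amide, may leave the acylation incomplete. The fallback sets out from 5 and returns at 17; it replaces the acylation by an aldol addition to an aldehyde, which outruns proton transfer. Wittig reaction of 5 with (triphenylphosphoranylidene)acetaldehyde (toluene, 80 °C) gives the (E)-enal F8. Hydrogenation over Pd/C saturates the C=C bond to give the 3-arylpropanal F9. Addition of ester lithium enolate 16 at −78 °C gives the β-hydroxy ester F10 as a mixture of diastereomers, and Dess–Martin periodinane oxidises it to 17.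

Further compounds
F1 | step 15 | methyl 2-[2-(propan-2-yl)-1,3-dioxolan-2-yl]acetate | COC(=O)CC1(C(C)C)OCCO1
F2 | step 15 | methyl 4-[[3-acetyl-6-methoxy-5-methyl-2,4-di(propan-2-yloxy)phenyl]methyl]-2-[(2R)-2-[tert-butyl(dimethyl)silyl]oxy-3-methylbut-3-en-1-yl]-3,5-dioxo-6-[2-(propan-2-yl)-1,3-dioxolan-2-yl]hexanoate | COC(=O)C(C[C@@H](O[Si](C)(C)C(C)(C)C)C(C)=C)C(=O)C(Cc1c(OC(C)C)c(C(C)=O)c(OC(C)C)c(C)c1OC)C(=O)CC1(C(C)C)OCCO1
F3 | step 15 | methyl 4-[[3-acetyl-6-methoxy-5-methyl-2,4-di(propan-2-yloxy)phenyl]methyl]-2-[(2R)-2-[tert-butyl(dimethyl)silyl]oxy-3-methylbut-3-en-1-yl]-8-methyl-3,5,7-trioxononanoate | COC(=O)C(C[C@@H](O[Si](C)(C)C(C)(C)C)C(C)=C)C(=O)C(Cc1c(OC(C)C)c(C(C)=O)c(OC(C)C)c(C)c1OC)C(=O)CC(=O)C(C)C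
F4 | step 15 | 1-[3-[[3-acetyl-6-methoxy-5-methyl-2,4-di(propan-2-yloxy)phenyl]methyl]-5-[(2R)-2-[tert-butyl(dimethyl)silyl]oxy-3-methylbut-3-en-1-yl]-2,4,6-trihydroxyphenyl]-2-methylpropan-1-one | C=C(C)[C@H](O[Si](C)(C)C(C)(C)C)Cc1c(O)c(Cc2c(OC(C)C)c(C(C)=O)c(OC(C)C)c(C)c2OC)c(O)c(C(=O)C(C)C)c1O
F5 | step 16 | 1-[3-[[3-acetyl-6-methoxy-5-methyl-2,4-di(propan-2-yloxy)phenyl]methyl]-4,6-dihydroxy-5-[(2R)-2-hydroxy-3-methylbut-3-en-1-yl]-2-(propan-2-yloxy)phenyl]-2-methylpropan-1-one | C=C(C)[C@H](O)Cc1c(O)c(Cc2c(OC(C)C)c(C(C)=O)c(OC(C)C)c(C)c2OC)c(OC(C)C)c(C(=O)C(C)C)c1O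
F6 | step 16 | triacetate of F5 (side-chain O-acetyl, a2 and a6 O-acetyl) | C=C(C)[C@H](OC(C)=O)Cc1c(OC(C)=O)c(Cc2c(OC(C)C)c(C(C)=O)c(OC(C)C)c(C)c2OC)c(OC(C)C)c(C(=O)C(C)C)c1OC(C)=O
F7 | step 16 | triacetate of 32 (side-chain O-acetyl, a2 and a6 O-acetyl; a4, b2 and b4 hydroxyls free) | C=C(C)[C@H](OC(C)=O)Cc1c(OC(C)=O)c(Cc2c(O)c(C(C)=O)c(O)c(C)c2OC)c(O)c(C(=O)C(C)C)c1OC(C)=O
F8 | step 10 | (2E)-3-[3-acetyl-6-methoxy-5-methyl-2,4-di(propan-2-yloxy)phenyl]prop-2-enal | CC(=O)c1c(OC(C)C)c(/C=C/C=O)c(OC)c(C)c1OC(C)C
F9 | step 10 | 3-[3-acetyl-6-methoxy-5-methyl-2,4-di(propan-2-yloxy)phenyl]propanal | CC(=O)c1c(OC(C)C)c(CCC=O)c(OC)c(C)c1OC(C)C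
F10 | step 10 | methyl 5-[3-acetyl-6-methoxy-5-methyl-2,4-di(propan-2-yloxy)phenyl]-2-[(2R)-2-[tert-butyl(dimethyl)silyl]oxy-3-methylbut-3-en-1-yl]-3-hydroxypentanoate (diastereomer mixture) | COC(=O)C(C[C@@H](O[Si](C)(C)C(C)(C)C)C(C)=C)C(O)CCc1c(OC(C)C)c(C(C)=O)c(OC(C)C)c(C)c1OC
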